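Start from the late readings of Monday's run and follow one molecule of starting material through them.

common to all: gas phase 41 mM (held); free catalyst 7.5 mM
- Monday's: starting material 0.22 M; run made earlier
- flask: starting material 0.15 M; time 25 min

Monday's run (percent of the starting material charged)

| time / min | product / % | starting material / % |
|---|---|---|
| 0.500 | 0.3 | 98.8 |
| 1.33 | 2.2 | 98.3 |
| 2.50 | 5.8 | 94.8 |
| 4.00 | 9.3 | 91.4 |
| 6.00 | 12.8 | 86.1 |
| 8.00 | 17.2 | 82.2 |

(scatter of a reading: 0.5 percentage points)

- at the start none of the gas phase is in solution

- amount of product at 25 min, in percent of the starting material charged
- concentration of dissolved gas in solution at 12 min, in percent of saturation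
- the change that raises the amount of product at 25 min, in percent of the starting material charged most ("none" if none brings more than 2 percentage points) (maple / cedar / oak / none)
- amount of product at 25 min, in percent of the starting material charged, after oak

- maple: doubling the saturation concentration of gas phase, all else as stated
- cedar: doubling the amount of free catalyst, all else as stated
- oak: doubling the transfer coefficient of the gas phase, all else as stated

The molecule stands at a fork: it can become product or go elsewhere. At 8.00 min in Monday's run, product and starting material add up to 99.4 %, which is a full count within the scatter, so read what left the starting material as product.

Now ask what chance per minute the molecule has of turning. Between 2.50 min and 8.00 min, the logarithm of the unturned fraction of Monday's run falls at 0.0235 min⁻¹. This reading is the turning chance, the fraction of the still unturned molecules that turn per minute, a pseudo-first-order constant. Counted from zero, it gives 1.17 % at 0.500 min and 3.08 % at 1.33 min, above the 0.3 % and 2.2 % read. At the start none of the gas is in solution, so expect a short lag, and leave it out of the reckoning below.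

The flask has less starting material but the same gas and free catalyst, so assume the same chance, and assume that it lasts; one run cannot test either. The product at 25 min is then 44.4 %. Assume also that the chance goes with the catalyst: doubled, it gives 69.1 %. Monday's run varies neither the catalyst nor the gas, and the same assumption for the gas gives maple that figure too, so back cedar as a bare guess.

The forecast gives 50 %, above my figure, with 93 % of saturation, 52 % after oak and maple as best: “Maple doubles the rate with no transfer penalty”.

The flask gives 43.7 %, 94.5 % of saturation, 45.3 % after oak and cedar as best.

    gas phase ⇌ dissolved gas, rate k1*(csat - [dissolved gas]) (kL = 0.0200 s⁻¹)
    starting material + dissolved gas + free catalyst → free catalyst + product (k = 2.30 L² mol⁻² s⁻¹)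
    starting material + free catalyst → spent catalyst (k = 0.00330 L mol⁻¹ s⁻¹)
    dissolved gas + free catalyst ⇌ idle complex, settled at all times (K = 8.10 L mol⁻¹)

Read backwards, the flask's 43.7 % is an average chance of 0.0230 min⁻¹, beside the 0.0235 min⁻¹ from Monday's run. Scaled to the neighbour flask with 0.019 M of free catalyst, the chance reckons 77.4 %, and that neighbour stands at 75.5 %. Part of what holds the flask at 43.7 % at 25 min is the time given, acting together with free catalyst turning into spent catalyst: take that turning away and the product at 25 min stands at 52.0 %, and left for 250 min the flask reaches 93.3 %.

All runs are simulated from invented constants; the scatter is artificial.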